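1. Isomerisation moves material between target and isomer of the product and leaves c(target) + c(isomer) unchanged, so this step lowers the share of target in that sum, while fresh target formed meanwhile raises it.

common to all: starting material 0.050 M

| flask | reagent | protic impurity | temperature | remark | time |
|---|---|---|---|---|---|
| eta | 1 equiv | 2.5 mM | 110 °C | run made earlier |  |
| gamma | 1.5 equiv | 2.5 mM | 110 °C | run made earlier |  |
| south-west | 1.00 equiv (fed, over 15 d) | 2.50 mM | 110 °C | all else is in the flask from the start; the feed brings no volume worth counting | 20 d |
| south | 1.00 equiv | 2.50 mM |  | everything together at the start at 90 °C, warmed to 110 °C at 15 d | 20 d |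
| west | 1.00 equiv (fed, over 15 d) | 2.50 mM |  | the addition at 90 °C, then warmed to 110 °C; the feed brings no volume worth counting | 20 d |
| south-east | 1.00 equiv | 2.50 mM | 110 °C | everything together at the start | 20 d |

- eta (time / d: target / %, isomer of the product / %): 2.50: 59.8, 3.3; 8.00: 68.6, 15.9; 12.0: 64.3, 24.0; 20.0: 55.7, 35.8
- gamma (time / d: target / %, isomer of the product / %): 1.67: 64.6, 2.4; 3.00: 77.5, 5.6; 5.00: 80.0, 11.4; 6.00: 78.9, 14.7

(standard deviation of a reading: 0.3 percentage points)

* which flask leads in share of target in target plus isomer of the product ("all alike" within 1.5 percentage points) (south-west / south / west / south-east / all alike)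
* share of target in target plus isomer of the product at the end, south-west
* share of target in target plus isomer of the product at the end, south
* share of target in target plus isomer of the product at the end, west
* share of target in target plus isomer of the product at the end, south-east

- what was read earlier has a scatter of 0.3 percentage points, one standard deviation
- the earlier runs do not show what temperature does; that part of a forecast is a guess

2. In the gamma run, between 3.00 d and 5.00 d, I divided the isomer gained per day by the mean target present. This gave a reading of 0.0368 d⁻¹ for k, a first-order rate constant of target going to isomer, taken as one-way.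

3. Integrating a one-way first-order loss of target that is all present at the start gives share = exp(−k·t). In the eta run at 20.0 d the share was 60.9 %, so ln(1/share)/k came to 13.5 d. I called this the hot age: the days at 110 °C that target, all present at the start and lost one way, would need to fall to that share. South-east repeats eta, so I expected the same there.

4. Then I turned the question round: what would let south lose its lead over south-east? South has 5.00 d hot, so its 15 d at 90 °C would have to supply the other 8.50 d of hot age. On this rough reckoning, cooling would then have to slow isomerisation by a factor of 1.77 or less. If the cold stretch added nothing, I reckoned a share of 83.2 %.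

5. The forecast named west, with 72 % for south-west, 79 % for south, 83 % for west and 60.9 % for south-east. Its ground for the cold flasks was: “For 90 °C I guess both rates fall about fourfold”. That guess lay beyond my limit.

6. The flasks gave 70.9 % for south-west, 83.2 % for south, 84.9 % for west and 60.6 % for south-east. West led, but its lead over south was 1.7 percentage points against a margin of 1.5 points.

    starting material → intermediate (k = 3.75 × 10⁻⁵ s⁻¹, Ea = 121 kJ mol⁻¹)
    reagent + intermediate → target (k = 2.00 × 10⁻⁴ L mol⁻¹ s⁻¹, Ea = 96.0 kJ mol⁻¹)
    starting material + protic impurity → quenched substrate (k = 0.00510 L mol⁻¹ s⁻¹, Ea = 63.0 kJ mol⁻¹)
    target ⇌ isomer of the product (K = 1.62, k = 4.30 × 10⁻⁷ s⁻¹, Ea = 128 kJ mol⁻¹, ΔH = −47.0 kJ mol⁻¹)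
    (constants at 110 °C)

West ended with a hot age of 4.45 d, below its 5.00 d after warming and far below the 13.5 d of eta. In west, half of the turnover of target into isomer up to 20 d was done by 17.4 d, later than the warming at 15 d. The neighbour of west with 0.400 equiv of reagent gave a share of 84.8 %, a hot age of 4.48 d, with 56.3 % still standing as intermediate.

The runs were generated by integration for substances that don't exist, noise included.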